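Ring numbering used throughout: O1, C2 (carries the 4‑hydroxy‑3‑methoxyphenyl group), C3 (CH2OH), C4 (aroyl), C5 (CH2). Compound numbers are those of the steps below; the target is 20.

## Analysis of the target

Compound 20 is a monocyclic lignan with a single oxolane ring that bears an aryl group at C2, a hydroxymethyl group at C3 and a 4‑hydroxy‑3,5‑dimethoxybenzoyl group at C4. The three contiguous stereocentres are (2S,3R,4S): neighbouring substituents lie on opposite faces (2,3‑trans, 3,4‑trans), so the groups at C2 and C4 are cis to each other. This all‑trans pattern has no vicinal cis interaction and is therefore the thermodynamic one at the centres that can be made acidic, namely C4 (α to the ketone) and C3 (once CH2OH is carried as an ester). C2 cannot be corrected by enolisation, so it must be set correctly; it is also a benzylic ether para to a phenolic oxygen and is acid‑labile. O1 is β to the ketone through C5, so strong base can open the ring by β‑elimination; two electron‑rich phenols and a primary alcohol γ to the ketone are the other sensitive groups. The difficulty is absolute control over three adjacent centres with three different carbon substituents, while two similar oxygenated arenes must take different roles (aryl on C2, aroyl on C4). The plan rests on two readings of the ring: O1–C5–C4, with the carbonyl carbon disguised as a 1‑arylvinyl group, is an alkoxide tethered to a 2‑aryl‑allyl cation, and C2–C3 is the C=C bond of an arylidene malonate.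

## Retrosynthetic reasoning

**20 ⇒ 19.** The two phenolic O–H bonds are traced back to O–benzyl bonds. Both phenols must stay masked through organolithium, ylide, palladium, alkoxide, hydride and oxidant chemistry, and a benzyl ether survives all of these. The forward step must remove two benzyl groups without reducing the aryl ketone or the benzylic C2–O1 bond.

**19 ⇒ 17 (through 18).** The C=O of the aroyl group is traced back to C=CH2. The alkene is what makes C4 an allyl terminus in the key step, so the disguise costs nothing extra. Because it is inert to hydride, the ester at C3 can be reduced before the ketone exists, and no ketone protection or redox correction is needed. The forward step must cleave an electron‑rich 1,1‑disubstituted alkene beside two oxygenated arenes and a free alcohol.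

**17 ⇒ 16 ⇒ 15 ⇒ 14.** These are adjustments at C3 only: the CH2OH comes from an ester, the ester is brought to the face opposite both neighbours by equilibration, and before that one of two geminal esters is excised. The second ester is the price of a sufficiently electrophilic two‑carbon partner and a carbanion soft enough for allylic alkylation. The equilibration is placed while C3 is the only acidic centre, so that C2 and C4 act as fixed reference points. This requires the 2,4‑cis ring from the key step.

**14 ⇒ 9 + 12 (through 13).** The ring is cut at O1–C2 and C3–C4. This is the only pair of cuts that puts one arene in each fragment, leaves both fragments free of stereochemical requirements (9 is racemic, 12 is achiral), and makes the two ring bonds with matched polarity: alkoxide to the β‑carbon of an acceptor, stabilised carbanion to an allyl cation. It gains the ring, two skeletal bonds and the stereocentres C2 and C4 in one catalytic operation. The forward reaction has four tasks: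
- trap the alkoxide of zwitterion 13 with a weakly electrophilic alkene before 13 decays;
- close at the substituted allyl terminus (five‑membered, not seven‑membered ring);
- fix the face of the allyl unit through a chiral ligand on palladium;
- deliver the 2,4‑cis relationship.

**12 ⇒ 10 + 11.** The C2=C3 bond is cut by a Knoevenagel disconnection. Aldehyde 10 already carries the C2 arene with its phenol protected, and 11 supplies C3 with both activating groups.

**9 ⇒ 8 ⇒ 7 ⇒ 6 ⇒ 5 ⇒ 2 + 3 (through 4) ⇒ 1.** The carbonate is the cyclic carbonic ester of diol 8, and the diol is unmasked from acetonide 7. The C=CH2 bond of 7 comes from ketone 6 by methylenation, and 6 from carbinol 5 by oxidation. The aryl–carbon bond of 5 is cut to aryllithium 4 (from bromide 2, the benzyl ether of phenol 1) and the three‑carbon aldehyde 3. The cut is made at the aryl–carbon bond because it uses the arene as a nucleophile at its only halogenated position and brings in C4, C5 and O1 as one commercial piece.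

## Alternatives that were turned down

**Alternative 1: Prins–pinacol assembly.**
- Disconnection: O1–C2, C2–C3 and C4–C5. The pieces are the tertiary allylic diol (E)‑5‑(tert‑butyldiphenylsilyloxy)‑2‑(3,5‑dimethoxy‑4‑pivaloyloxyphenyl)pent‑3‑ene‑1,2‑diol A1 and the aldehyde 4‑formyl‑2‑methoxyphenyl pivalate A2.
- Forward key step: A1 and A2 are condensed to the cyclic acetal, and SnCl4 opens it to an oxocarbenium ion on the primary oxygen. The alkene attacks (C2–C3), the resulting cation lies next to the tertiary carbinol, the CH2O carbon migrates (C4–C5) and the carbinol carbon becomes the aroyl carbonyl, giving oxolane A3.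
- For: three ring bonds and the ketone at its final oxidation level arise from two fragments of similar size, with no carbon to remove afterwards.
- Against: all absolute stereochemistry must be stored in the tertiary benzylic carbinol of A1. That centre is consumed in the step and, next to an oxygenated arene, can ionise under SnCl4 before the acetal opens. This forces both phenols to be acylated. Enantiopure A1 needs its own asymmetric oxidation sequence. The aryl‑conjugated oxocarbenium ion cyclises slowly and can scramble configuration through reversible oxonia‑Cope pathways.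
- Comparison: on bonds per step and redox economy this alternative is stronger. The chosen route offers absolute control from a catalyst acting on racemic 9, a ring‑forming step under neutral conditions, and precursors without stereochemical requirements.

**Alternative 2: titanium‑mediated epoxide‑opening radical cyclisation.**
- Disconnection: C3–C4 only, back to the propargyl ether of an epoxy alcohol, A4.
- Forward key step: Cp2TiCl (trivalent titanium, from Cp2TiCl2 and Zn) opens the oxirane homolytically to the secondary radical at C3 and a titanium alkoxide on the future CH2OH. 5‑exo‑dig addition to the arylalkyne and quenching of the vinyl radical give the 4‑benzylidene oxolane A5.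
- For: this closure mode is dependable for 2‑aryl‑3‑hydroxymethyl oxolanes, the 2,3‑trans relationship follows from an equatorial C2 aryl group, and CH2OH arrives free and at its final oxidation level. C2 is accessible by a Sharpless epoxidation with kinetic resolution.
- Against: only one skeletal bond is made. The benzylidene group of A5 still needs hydroboration–oxidation and a selective oxidation of a secondary benzylic alcohol beside the primary one. Titanium is stoichiometric, kinetic resolution discards half of the carbinol, and the arylalkyne needs a cross‑coupling.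
- Comparison: the ring closure is better precedented than the chosen key step, which is conceded. The chosen route forms two bonds and two stereocentres catalytically, uses all of racemic 9, and brings in the aroyl carbon one cleavage away from the ketone.

**Alternative 3: oxocarbenium–allylsilane annulation.**
- Disconnection: O1–C2 and C2–C3, with 10 as C2 and the hydroxy allylsilane A6 as the C3–C4–C5–O1 unit.
- Forward key step: TMSOTf condenses A6 with 10 to an oxocarbenium ion, the allylsilane attacks through its γ‑carbon (C3) and silicon is lost. Oxolane A7 results, with a vinyl group on C3 that later gives CH2OH by ozonolysis and reduction.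
- For: 10 is used directly, and the all‑trans relative configuration should arise kinetically with every substituent pseudo‑equatorial, so no epimerisation is needed.
- Against: A6 must already contain C4 and the benzylic carbinol as defined stereocentres, which moves the stereochemical work into a long linear preparation, and the carbinol centre is made only to be oxidised away. The benzylic silyl ether on a trioxygenated arene can ionise under TMSOTf. The arene‑stabilised oxocarbenium ion closes slowly because the O1=C2 bond lies inside the forming ring. Ozonolysis near electron‑rich arenes, reduction, desilylation, benzylic oxidation and hydrogenolysis still follow.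
- Comparison: this alternative is stronger on relative stereocontrol within the ring‑forming event. The chosen route is shorter to its precursors and concentrates the stereochemical risk in one catalytic step fed by partners made by routine reactions.

Key step: step 8

Assumption: the stereocentre of aldehyde 3 is erased when carbonate 9 ionises, so 3 may be used as the racemate or as either commercial enantiomer; compounds 3 and 5–9 are drawn without configuration.

## Route

CIP descriptors change along the route because substituent priorities change; the spatial arrangement at C2 and C4 is the same from 14 to 20.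

Step 1
Reactants: 1 4‑bromo‑2,6‑dimethoxyphenol
Product: 2 2‑(benzyloxy)‑5‑bromo‑1,3‑dimethoxybenzene
Conditions: BnBr, K2CO3, DMF, 60 °C
Reagents that add atoms: benzyl bromide, BrCc1ccccc1
Why: Williamson ether synthesis; the phenoxide flanked by two methoxy groups is still alkylated readily by a primary benzylic halide in a dipolar aprotic solvent.

Step 2
Reactants: 2 2‑(benzyloxy)‑5‑bromo‑1,3‑dimethoxybenzene; 3 2,2‑dimethyl‑1,3‑dioxolane‑4‑carbaldehyde
Product: 5 [4‑(benzyloxy)‑3,5‑dimethoxyphenyl](2,2‑dimethyl‑1,3‑dioxolan‑4‑yl)methanol (both diastereomers), via aryllithium 4 (not isolated)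
Conditions: n‑BuLi, THF, −78 °C; then 3, −78 → 0 °C; H2O
Reagents that add atoms: none
Why: Bromine–lithium exchange is faster than ortho‑lithiation or benzylic deprotonation at −78 °C, and the aryllithium adds to the α‑alkoxy aldehyde (1,2‑addition); the carbinol configuration is irrelevant because it is oxidised next.

Step 3
Reactants: 5 [4‑(benzyloxy)‑3,5‑dimethoxyphenyl](2,2‑dimethyl‑1,3‑dioxolan‑4‑yl)methanol
Product: 6 [4‑(benzyloxy)‑3,5‑dimethoxyphenyl](2,2‑dimethyl‑1,3‑dioxolan‑4‑yl)methanone
Conditions: Dess–Martin periodinane, CH2Cl2, 0 °C → rt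
Reagents that add atoms: none
Why: Dess–Martin oxidation of a secondary benzylic alcohol; the conditions are mild enough for the acetonide and the benzyl ether.

Step 4
Reactants: 6 [4‑(benzyloxy)‑3,5‑dimethoxyphenyl](2,2‑dimethyl‑1,3‑dioxolan‑4‑yl)methanone
Product: 7 4‑{1‑[4‑(benzyloxy)‑3,5‑dimethoxyphenyl]ethenyl}‑2,2‑dimethyl‑1,3‑dioxolane
Conditions: Ph3PCH3Br, KOtBu, THF, 0 °C → rt
Reagents that add atoms: methyltriphenylphosphonium bromide, C[P+](c1ccccc1)(c1ccccc1)c1ccccc1.[Br-]
Why: Wittig methylenation; the aryl ketone has free ortho positions and should accept the unhindered ylide, which is added cold to limit enolisation of the α‑alkoxy ketone.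

Step 5
Reactants: 7 4‑{1‑[4‑(benzyloxy)‑3,5‑dimethoxyphenyl]ethenyl}‑2,2‑dimethyl‑1,3‑dioxolane
Product: 8 3‑[4‑(benzyloxy)‑3,5‑dimethoxyphenyl]but‑3‑ene‑1,2‑diol
Conditions: AcOH/H2O (4:1), 40 °C
Reagents that add atoms: none
Why: Acetal hydrolysis under weak acid; acetic acid is too weak to protonate the styrene‑type alkene, so the allylic diol should be released without hydration or rearrangement.

Step 6
Reactants: 8 3‑[4‑(benzyloxy)‑3,5‑dimethoxyphenyl]but‑3‑ene‑1,2‑diol
Product: 9 4‑{1‑[4‑(benzyloxy)‑3,5‑dimethoxyphenyl]ethenyl}‑1,3‑dioxolan‑2‑one (racemic)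
Conditions: CDI, DMAP (cat.), CH2Cl2, rt
Reagents that add atoms: 1,1'‑carbonyldiimidazole, O=C(n1ccnc1)n1ccnc1
Why: Carbonylation of a 1,2‑diol; acylation of the primary hydroxyl followed by 5‑exo closure by the secondary hydroxyl gives the cyclic carbonate under neutral conditions.

Step 7
Reactants: 10 4‑(benzyloxy)‑3‑methoxybenzaldehyde; 11 dimethyl malonate
Product: 12 dimethyl 2‑[4‑(benzyloxy)‑3‑methoxybenzylidene]malonate
Conditions: piperidine (cat.), AcOH (cat.), toluene, reflux, Dean–Stark
Reagents that add atoms: none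
Why: Knoevenagel condensation driven by azeotropic removal of water; the product has no alkene stereochemistry to control and no enolisable position.

Step 8
Reactants: 9 4‑{1‑[4‑(benzyloxy)‑3,5‑dimethoxyphenyl]ethenyl}‑1,3‑dioxolan‑2‑one; 12 dimethyl 2‑[4‑(benzyloxy)‑3‑methoxybenzylidene]malonate
Product: 14 dimethyl (2R,4S)‑2‑[4‑(benzyloxy)‑3‑methoxyphenyl]‑4‑{1‑[4‑(benzyloxy)‑3,5‑dimethoxyphenyl]ethenyl}oxolane‑3,3‑dicarboxylate (2,4‑cis), via palladium‑bound zwitterion 13 (not isolated)
Conditions: Pd2(dba)3·CHCl3 (2.5 mol %), chiral phosphoramidite L* [O,O'‑(1,1'‑binaphthalene‑2,2'‑diyl) N,N‑bis(1‑phenylethyl)phosphoramidite, one enantiomer, 10 mol %], THF, 25–40 °C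
Reagents that add atoms: none
Why: Zerovalent palladium ionises the allylic C–O bond of 9 and CO2 is lost, giving zwitterion 13; its two diastereomeric allyl complexes interconvert through the σ‑bonded form at the unsubstituted CH2 terminus, so racemic 9 should converge on the ligand‑favoured complex. The alkoxide adds reversibly to the β‑carbon of 12 (O1–C2), and the malonate carbanion then attacks the substituted allyl terminus on the face opposite palladium (C3–C4), a 5‑exo closure that is preferred over 7‑endo attack at the CH2 terminus. The closest known reaction type is the palladium‑catalysed decarboxylative [3+2] cycloaddition of 4‑vinyl‑1,3‑dioxolan‑2‑ones (and vinyl oxiranes) with doubly activated alkenes under chiral phosphoramidite control; the aryl group on the central allyl carbon is the feature not yet tested. C4 is controlled by the ligand, through the allyl face that carries palladium when the C–C bond forms. C2 is set in the same closure: because the oxa‑Michael step is reversible, the adduct whose envelope transition state holds the C2 aryl group pseudo‑equatorial and on the side of the C4 substituent should cyclise faster, giving the 2,4‑cis ring. The step needs C‑alkylation to outrun O‑allylation and β‑hydride elimination of 13, which the two ester groups secure by providing a soft, persistent carbanion on a non‑enolisable acceptor. The ligand enantiomer that gives the (2R,4S) adduct cannot be predicted with confidence and is to be identified in a trial run.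

Step 9
Reactants: 14 dimethyl (2R,4S)‑2‑[4‑(benzyloxy)‑3‑methoxyphenyl]‑4‑{1‑[4‑(benzyloxy)‑3,5‑dimethoxyphenyl]ethenyl}oxolane‑3,3‑dicarboxylate
Product: 15 methyl (2S,4R)‑2‑[4‑(benzyloxy)‑3‑methoxyphenyl]‑4‑{1‑[4‑(benzyloxy)‑3,5‑dimethoxyphenyl]ethenyl}oxolane‑3‑carboxylate (both C3 epimers)
Conditions: LiCl, H2O, DMSO, 150 °C
Reagents that add atoms: none
Why: Krapcho dealkoxycarbonylation; chloride attacks an ester methyl group, so the crowded quaternary centre is no obstacle, and the aryl ethers are not activated by a para carbonyl at this stage; protonation of the ester enolate is expected to give both C3 epimers.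

Step 10
Reactants: 15 methyl (2S,4R)‑2‑[4‑(benzyloxy)‑3‑methoxyphenyl]‑4‑{1‑[4‑(benzyloxy)‑3,5‑dimethoxyphenyl]ethenyl}oxolane‑3‑carboxylate
Product: 16 methyl (2S,3S,4R)‑2‑[4‑(benzyloxy)‑3‑methoxyphenyl]‑4‑{1‑[4‑(benzyloxy)‑3,5‑dimethoxyphenyl]ethenyl}oxolane‑3‑carboxylate (2,3‑trans, 3,4‑trans)
Conditions: NaOMe, MeOH/THF, 50 °C
Reagents that add atoms: none
Why: Base‑mediated epimerisation through the ester enolate; C3 is the only acidic centre, and with C2 and C4 fixed and cis to each other the ester should settle on the face opposite both neighbours. Methoxide matches the ester, so exchange is degenerate, and ring opening by β‑elimination of O1 is the reverse of a 5‑endo closure and stereoelectronically disfavoured.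

Step 11
Reactants: 16 methyl (2S,3S,4R)‑2‑[4‑(benzyloxy)‑3‑methoxyphenyl]‑4‑{1‑[4‑(benzyloxy)‑3,5‑dimethoxyphenyl]ethenyl}oxolane‑3‑carboxylate
Product: 17 [(2S,3R,4R)‑2‑[4‑(benzyloxy)‑3‑methoxyphenyl]‑4‑{1‑[4‑(benzyloxy)‑3,5‑dimethoxyphenyl]ethenyl}oxolan‑3‑yl]methanol
Conditions: LiAlH4, THF, 0 °C
Reagents that add atoms: none
Why: Hydride reduction of the ester to the primary alcohol; the alkene, the aryl ethers and the ring are inert, and no stereocentre is touched.

Step 12
Reactants: 17 [(2S,3R,4R)‑2‑[4‑(benzyloxy)‑3‑methoxyphenyl]‑4‑{1‑[4‑(benzyloxy)‑3,5‑dimethoxyphenyl]ethenyl}oxolan‑3‑yl]methanol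
Product: 19 [4‑(benzyloxy)‑3,5‑dimethoxyphenyl]{(2S,3R,4S)‑2‑[4‑(benzyloxy)‑3‑methoxyphenyl]‑3‑(hydroxymethyl)oxolan‑4‑yl}methanone, via vicinal diol 18 (not isolated)
Conditions: OsO4 (cat.), NaIO4, 2,6‑lutidine, dioxane/H2O, rt
Reagents that add atoms: osmium tetroxide, O=[Os](=O)(=O)=O; sodium periodate (terminal oxidant that restores the osmium oxo groups), [Na+].[O-]I(=O)(=O)=O
Why: Lemieux–Johnson oxidation; OsO4 dihydroxylates the electron‑rich 1,1‑disubstituted alkene and NaIO4 cleaves the glycol to the aryl ketone, with 2,6‑lutidine as buffer. C4 becomes α to the ketone but already has the favoured trans arrangement, and the trans hydroxymethyl group cannot close a hemiketal.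

Step 13
Reactants: 19 [4‑(benzyloxy)‑3,5‑dimethoxyphenyl]{(2S,3R,4S)‑2‑[4‑(benzyloxy)‑3‑methoxyphenyl]‑3‑(hydroxymethyl)oxolan‑4‑yl}methanone
Product: 20 (4‑hydroxy‑3,5‑dimethoxyphenyl)[(2S,3R,4S)‑2‑(4‑hydroxy‑3‑methoxyphenyl)‑3‑(hydroxymethyl)oxolan‑4‑yl]methanone
Conditions: H2 (1 atm), Pd/C, EtOAc, rt
Reagents that add atoms: none
Why: Catalytic hydrogenolysis of two aryl benzyl ethers; in a neutral, non‑protic solvent the donor‑substituted aryl ketone and the cyclic benzylic ether should be reduced much more slowly, and the reaction is stopped after two equivalents of hydrogen are taken up.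

## Compound list

1 | 4‑bromo‑2,6‑dimethoxyphenol | COc1cc(Br)cc(OC)c1O | starting material
2 | 2‑(benzyloxy)‑5‑bromo‑1,3‑dimethoxybenzene | COc1cc(Br)cc(OC)c1OCc1ccccc1 | intermediate
3 | 2,2‑dimethyl‑1,3‑dioxolane‑4‑carbaldehyde | CC1(C)OCC(C=O)O1 | starting material
4 | [4‑(benzyloxy)‑3,5‑dimethoxyphenyl]lithium | [Li]c1cc(OC)c(OCc2ccccc2)c(OC)c1 | intermediate
5 | [4‑(benzyloxy)‑3,5‑dimethoxyphenyl](2,2‑dimethyl‑1,3‑dioxolan‑4‑yl)methanol, both diastereomers | CC1(C)OCC(O1)C(O)c1cc(OC)c(OCc2ccccc2)c(OC)c1 | intermediate
6 | [4‑(benzyloxy)‑3,5‑dimethoxyphenyl](2,2‑dimethyl‑1,3‑dioxolan‑4‑yl)methanone | CC1(C)OCC(O1)C(=O)c1cc(OC)c(OCc2ccccc2)c(OC)c1 | intermediate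
7 | 4‑{1‑[4‑(benzyloxy)‑3,5‑dimethoxyphenyl]ethenyl}‑2,2‑dimethyl‑1,3‑dioxolane | C=C(c1cc(OC)c(OCc2ccccc2)c(OC)c1)C1COC(C)(C)O1 | intermediate
8 | 3‑[4‑(benzyloxy)‑3,5‑dimethoxyphenyl]but‑3‑ene‑1,2‑diol | C=C(c1cc(OC)c(OCc2ccccc2)c(OC)c1)C(O)CO | intermediate
9 | 4‑{1‑[4‑(benzyloxy)‑3,5‑dimethoxyphenyl]ethenyl}‑1,3‑dioxolan‑2‑one, racemic | C=C(c1cc(OC)c(OCc2ccccc2)c(OC)c1)C1COC(=O)O1 | intermediate
10 | 4‑(benzyloxy)‑3‑methoxybenzaldehyde | COc1cc(C=O)ccc1OCc1ccccc1 | starting material
11 | dimethyl malonate | COC(=O)CC(=O)OC | starting material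
12 | dimethyl 2‑[4‑(benzyloxy)‑3‑methoxybenzylidene]malonate | COC(=O)C(=Cc1ccc(OCc2ccccc2)c(OC)c1)C(=O)OC | intermediate
13 | zwitterion from 9 after ionisation and decarboxylation: divalent palladium 2‑aryl‑allyl cation with a pendant alkoxide (chiral ligand omitted, drawn as the terminal σ‑allyl form) | [O-]CC=C(C[Pd+])c1cc(OC)c(OCc2ccccc2)c(OC)c1 | intermediate
14 | dimethyl (2R,4S)‑2‑[4‑(benzyloxy)‑3‑methoxyphenyl]‑4‑{1‑[4‑(benzyloxy)‑3,5‑dimethoxyphenyl]ethenyl}oxolane‑3,3‑dicarboxylate, 2,4‑cis | COc1cc([C@H]2OC[C@@H](C(=C)c3cc(OC)c(OCc4ccccc4)c(OC)c3)C2(C(=O)OC)C(=O)OC)ccc1OCc1ccccc1 | intermediate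
15 | methyl (2S,4R)‑2‑[4‑(benzyloxy)‑3‑methoxyphenyl]‑4‑{1‑[4‑(benzyloxy)‑3,5‑dimethoxyphenyl]ethenyl}oxolane‑3‑carboxylate, both C3 epimers | COc1cc([C@H]2OC[C@@H](C(=C)c3cc(OC)c(OCc4ccccc4)c(OC)c3)C2C(=O)OC)ccc1OCc1ccccc1 | intermediate
16 | methyl (2S,3S,4R)‑2‑[4‑(benzyloxy)‑3‑methoxyphenyl]‑4‑{1‑[4‑(benzyloxy)‑3,5‑dimethoxyphenyl]ethenyl}oxolane‑3‑carboxylate | COc1cc([C@H]2OC[C@@H](C(=C)c3cc(OC)c(OCc4ccccc4)c(OC)c3)[C@@H]2C(=O)OC)ccc1OCc1ccccc1 | intermediate
17 | [(2S,3R,4R)‑2‑[4‑(benzyloxy)‑3‑methoxyphenyl]‑4‑{1‑[4‑(benzyloxy)‑3,5‑dimethoxyphenyl]ethenyl}oxolan‑3‑yl]methanol | COc1cc([C@H]2OC[C@@H](C(=C)c3cc(OC)c(OCc4ccccc4)c(OC)c3)[C@@H]2CO)ccc1OCc1ccccc1 | intermediate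
18 | 1‑[4‑(benzyloxy)‑3,5‑dimethoxyphenyl]‑1‑{(2S,3R,4S)‑2‑[4‑(benzyloxy)‑3‑methoxyphenyl]‑3‑(hydroxymethyl)oxolan‑4‑yl}ethane‑1,2‑diol, both epimers at the new carbinol | COc1cc([C@H]2OC[C@@H](C(O)(CO)c3cc(OC)c(OCc4ccccc4)c(OC)c3)[C@@H]2CO)ccc1OCc1ccccc1 | intermediate
19 | [4‑(benzyloxy)‑3,5‑dimethoxyphenyl]{(2S,3R,4S)‑2‑[4‑(benzyloxy)‑3‑methoxyphenyl]‑3‑(hydroxymethyl)oxolan‑4‑yl}methanone | COc1cc([C@H]2OC[C@@H](C(=O)c3cc(OC)c(OCc4ccccc4)c(OC)c3)[C@@H]2CO)ccc1OCc1ccccc1 | intermediate
20 | (4‑hydroxy‑3,5‑dimethoxyphenyl)[(2S,3R,4S)‑2‑(4‑hydroxy‑3‑methoxyphenyl)‑3‑(hydroxymethyl)oxolan‑4‑yl]methanone | COc1cc([C@H]2OC[C@@H](C(=O)c3cc(OC)c(O)c(OC)c3)[C@@H]2CO)ccc1O | target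

## Step count and least certain steps

Total: 13 steps. Longest linear sequence: 12 steps (steps 1–6 and 8–13); step 7 is a one‑step side branch.

**Step 8 (key step).**
- What may go wrong: the oxa‑Michael addition may be too slow or too reversible, because the para‑alkoxy group lowers the electrophilicity of 12. Zwitterion 13 would then decay by β‑hydride elimination or self‑condensation. The aryl group on the central allyl carbon also weakens the usual syn preference of the terminal substituent, so facial selectivity at C4 or the 2,4‑diastereoselectivity could be poor.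
- Fallback: it sets out from 10 and 9 and returns at 15. Condensation of 10 with 2,2‑dimethyl‑1,3‑dioxane‑4,6‑dione gives the much stronger acceptor 5‑[4‑(benzyloxy)‑3‑methoxybenzylidene]‑2,2‑dimethyl‑1,3‑dioxane‑4,6‑dione F1. Its cycloaddition with 9 under Pd2(dba)3·CHCl3 and the same ligand should give the spiro adduct (1R,4S)‑1‑[4‑(benzyloxy)‑3‑methoxyphenyl]‑4‑{1‑[4‑(benzyloxy)‑3,5‑dimethoxyphenyl]ethenyl}‑8,8‑dimethyl‑2,7,9‑trioxaspiro[4.5]decane‑6,10‑dione F2. NaOMe in MeOH opens the dioxanedione, and acidification gives the malonic half ester (2R,4S)‑2‑[4‑(benzyloxy)‑3‑methoxyphenyl]‑4‑{1‑[4‑(benzyloxy)‑3,5‑dimethoxyphenyl]ethenyl}‑3‑(methoxycarbonyl)oxolane‑3‑carboxylic acid F3, which should decarboxylate on warming in DMSO to 15. This replaces both the acceptor and the Krapcho step.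

**Step 10.**
- What may go wrong: enolisation of the hindered ester may be slow, so equilibration stays incomplete. Forcing it invites β‑elimination of O1 from C2 by the ester enolate, a ring opening that would erode configurational integrity.
- Fallback: it sets out from 15 and returns at 17, moving the epimerisation to the aldehyde oxidation level where an amine base suffices. i‑Bu2AlH in CH2Cl2 at −78 °C should give (2S,4R)‑2‑[4‑(benzyloxy)‑3‑methoxyphenyl]‑4‑{1‑[4‑(benzyloxy)‑3,5‑dimethoxyphenyl]ethenyl}oxolane‑3‑carbaldehyde F4 as its C3 epimers. DBU in CH2Cl2 at room temperature should equilibrate it to the (2S,3S,4R) aldehyde F5, and NaBH4 in MeOH at 0 °C reduces F5 to 17.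

**Step 4.**
- What may go wrong: the basic ylide may enolise the α‑alkoxy ketone instead of adding, and the enolate can expel the β‑oxygen of the acetonide, consuming material.
- Fallback: it sets out from 6 and returns at 7 by a Peterson olefination with a non‑basic nucleophile. Me3SiCH2MgCl with anhydrous CeCl3 in THF at −78 °C should add to the ketone and give 1‑[4‑(benzyloxy)‑3,5‑dimethoxyphenyl]‑1‑(2,2‑dimethyl‑1,3‑dioxolan‑4‑yl)‑2‑(trimethylsilyl)ethan‑1‑ol F6. KH in THF then brings about syn‑elimination to 7.

**Step 13.**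
- What may go wrong: over‑reduction. The C2–O1 bond is a benzylic ether on an oxygenated arene and may be hydrogenolysed, opening the ring, or the aryl ketone may be reduced once the phenols are free.
- Fallback: it sets out from 19 and returns at 20 without any reductant and makes no new compound (F0). Lewis‑acid debenzylation with BCl3 and pentamethylbenzene as cation scavenger in CH2Cl2 at −78 °C should cleave only the aryl benzyl ethers at that temperature.

## Further compounds

F1 | step 8 | 5‑[4‑(benzyloxy)‑3‑methoxybenzylidene]‑2,2‑dimethyl‑1,3‑dioxane‑4,6‑dione | COc1cc(C=C2C(=O)OC(C)(C)OC2=O)ccc1OCc1ccccc1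
F2 | step 8 | (1R,4S)‑1‑[4‑(benzyloxy)‑3‑methoxyphenyl]‑4‑{1‑[4‑(benzyloxy)‑3,5‑dimethoxyphenyl]ethenyl}‑8,8‑dimethyl‑2,7,9‑trioxaspiro[4.5]decane‑6,10‑dione | COc1cc([C@H]2OC[C@@H](C(=C)c3cc(OC)c(OCc4ccccc4)c(OC)c3)C23C(=O)OC(C)(C)OC3=O)ccc1OCc1ccccc1
F3 | step 8 | (2R,4S)‑2‑[4‑(benzyloxy)‑3‑methoxyphenyl]‑4‑{1‑[4‑(benzyloxy)‑3,5‑dimethoxyphenyl]ethenyl}‑3‑(methoxycarbonyl)oxolane‑3‑carboxylic acid, either configuration at C3 | COc1cc([C@H]2OC[C@@H](C(=C)c3cc(OC)c(OCc4ccccc4)c(OC)c3)C2(C(=O)O)C(=O)OC)ccc1OCc1ccccc1
F4 | step 10 | (2S,4R)‑2‑[4‑(benzyloxy)‑3‑methoxyphenyl]‑4‑{1‑[4‑(benzyloxy)‑3,5‑dimethoxyphenyl]ethenyl}oxolane‑3‑carbaldehyde, both C3 epimers | COc1cc([C@H]2OC[C@@H](C(=C)c3cc(OC)c(OCc4ccccc4)c(OC)c3)C2C=O)ccc1OCc1ccccc1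
F5 | step 10 | (2S,3S,4R)‑2‑[4‑(benzyloxy)‑3‑methoxyphenyl]‑4‑{1‑[4‑(benzyloxy)‑3,5‑dimethoxyphenyl]ethenyl}oxolane‑3‑carbaldehyde | COc1cc([C@H]2OC[C@@H](C(=C)c3cc(OC)c(OCc4ccccc4)c(OC)c3)[C@@H]2C=O)ccc1OCc1ccccc1
F6 | step 4 | 1‑[4‑(benzyloxy)‑3,5‑dimethoxyphenyl]‑1‑(2,2‑dimethyl‑1,3‑dioxolan‑4‑yl)‑2‑(trimethylsilyl)ethan‑1‑ol | CC1(C)OCC(O1)C(O)(C[Si](C)(C)C)c1cc(OC)c(OCc2ccccc2)c(OC)c1
F0 | step 13 | none | none
A1 | alternative 1 | (E)‑5‑(tert‑butyldiphenylsilyloxy)‑2‑(3,5‑dimethoxy‑4‑pivaloyloxyphenyl)pent‑3‑ene‑1,2‑diol, single enantiomer at the carbinol (sense to be matched to the target) | OCC(O)(/C=C/CO[Si](c1ccccc1)(c1ccccc1)C(C)(C)C)c1cc(OC)c(OC(=O)C(C)(C)C)c(OC)c1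
A2 | alternative 1 | 4‑formyl‑2‑methoxyphenyl pivalate | COc1cc(C=O)ccc1OC(=O)C(C)(C)C
A3 | alternative 1 | all‑trans 2‑aryl‑3‑(tert‑butyldiphenylsilyloxymethyl)‑4‑aroyl oxolane, both phenols as pivalates | COc1cc([C@H]2OC[C@@H](C(=O)c3cc(OC)c(OC(=O)C(C)(C)C)c(OC)c3)[C@@H]2CO[Si](c2ccccc2)(c2ccccc2)C(C)(C)C)ccc1OC(=O)C(C)(C)C
A4 | alternative 2 | 2‑{(R)‑[4‑(benzyloxy)‑3‑methoxyphenyl]({3‑[4‑(benzyloxy)‑3,5‑dimethoxyphenyl]prop‑2‑yn‑1‑yl}oxy)methyl}oxirane, oxirane carbon of either configuration | COc1cc([C@@H](OCC#Cc2cc(OC)c(OCc3ccccc3)c(OC)c2)C2CO2)ccc1OCc1ccccc1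
A5 | alternative 2 | trans‑2‑aryl‑3‑hydroxymethyl‑4‑benzylidene oxolane | COc1cc([C@H]2OC/C(=C\c3cc(OC)c(OCc4ccccc4)c(OC)c3)[C@@H]2CO)ccc1OCc1ccccc1
A6 | alternative 3 | (E)‑2‑{[4‑(benzyloxy)‑3,5‑dimethoxyphenyl][(tert‑butyldimethylsilyl)oxy]methyl}‑5‑(trimethylsilyl)pent‑3‑en‑1‑ol, configured as in A7 | OC[C@@H]([C@@H](O[Si](C)(C)C(C)(C)C)c1cc(OC)c(OCc2ccccc2)c(OC)c1)/C=C/C[Si](C)(C)C
A7 | alternative 3 | 2‑aryl‑3‑vinyl‑4‑[aryl(tert‑butyldimethylsilyloxy)methyl] oxolane | COc1cc([C@H]2OC[C@@H]([C@@H](O[Si](C)(C)C(C)(C)C)c3cc(OC)c(OCc4ccccc4)c(OC)c3)[C@@H]2C=C)ccc1OCc1ccccc1
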